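## The problem

The target is a longipinene-type diester. A cyclobutane (C1, C2, C8, C7) has its C1/C8 diagonal spanned on one face by the enone bridge C11(=O)–C10=C9(CH3) and its C2/C7 diagonal spanned on the other face by the chain C3–C4–C5–C6, so a bicyclo[3.1.1]heptenone and a seven-membered ring share the four-membered ring. Four of the six stereocenters (C1, C2, C7, C8) lie on the cyclobutane and are interlocked: once the ring exists, the only open question is which substituent on C2 (CH3 or C3) and on C7 (H or C6) points away from the enone bridge, and the seven-membered ring can close only if C3 and C6 both do. C3 (isobutyrate) and C5 (methacrylate) are 1,3-anti. C3 can control C5 through a directed reduction, but the cage cannot control C3, because at that ring the cage is almost mirror-symmetric about the plane through C2, C7 and C10. C2 is quaternary and sits next to the neopentyl C7, so every bond made to C2 is crowded. The chemistry is limited by the polymerisable methacrylate, by two different esters on a 1,3-diol (acyl migration), by the strained ring next to a carbonyl, and by β-oxygenated ketones that eliminate or cleave by retro-aldol reaction. The feature used here is that C3 and C5 carry oxygen with the CH2 C4 between them, while C3 and C6 hang cis from the cyclobutane less than 3 Å apart: a dipole on C5 and a vinyl group on C2 are held so that an N–O unit can be laid across C3 and C5 while the C4–C5 bond closes the seven-membered ring. That N–O bridge makes C5 a bridgehead, so C5 must stay tetrahedral in the adduct; the dipole therefore has to be a nitrone, not a nitrile oxide, whose adduct would need a planar C5=N at that bridgehead.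

## Retrosynthesis

**Ketone and methacrylate last (37 ⇒ 36 ⇒ 35 ⇒ 34).** The C11 carbonyl is traced to the allylic alcohol 36 and its silyl ether 35, and the C5–O acyl bond to the hydroxy ester 34. The enone is kept masked because the steps before it use a hydroxylamine, zinc, an N-chloroamine and a samarium catalyst. The methacrylate goes on only after the last reduction. The forward steps ask for acylation of a neopentyl secondary alcohol and oxidation of an allylic alcohol beside two esters.

**C5–H and the C3 ester together (34 ⇒ 31 + 32).** Cutting the C5–H bond and the C3–O acyl bond in one operation leads to the β-hydroxy ketone 31 and isobutyraldehyde 32. A Tishchenko-type intramolecular hydride shift sets C5 anti to C3 and leaves the acyl group on C3. Reduction followed by acylation would have to tell two neopentyl secondary hydroxyls apart.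

**Carbonyl from nitrogen (31 ⇒ 28 ⇒ 26).** The C5 ketone is traced to the primary amine 28, and the amine with the C3 hydroxyl to the N–O bond of the bridged isoxazolidine 26. This costs one step more than a direct route to the ketone, but it is the price of keeping C5 tetrahedral in the cycloadduct.

**The N–O bridge (26 ⇒ 25 ⇒ 22 + 24).** The C4–C5 and C3–O bonds are cut together, giving the nitrone 25, made in the flask from the vinyl aldehyde 22 and the sugar oxime 24. An aldol closure would also give the hydroxy ketone but has no handle on C3. The cycloaddition forms the seven-membered ring and places the C3 oxygen in one step, and the group on nitrogen is the only stereocontrolling element that sits at the reacting atoms. The precursor 22 is a plain bicycle with two one-carbon handles. The forward reaction must bond C5 to the alkene terminus and not to the inner carbon, and must take one alkene face.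

**Two aldehyde-level carbons from an ester and a nitrile (22 ⇒ 20 ⇒ 19 ⇒ 18 ⇒ 17).** The C5 aldehyde comes from the nitrile of 20, and the vinyl group from the aldehyde 19, the alcohol 18 and the ester 17. The nitrile has no α-hydrogen and is inert to every base used earlier. The order lets a borohydride take the ester while the nitrile stays, and an aluminium hydride is used only when no ester is left.

**The C2 methyl (17 ⇒ 15).** The C2–CH3 bond is cut to the bicyclic ester 15. The methyl is added after the ring is closed because the electrophile can reach the planar C2 only from the face of the C9–C11 bridge. Closing the ring with the methyl already on the enolate carbon would be expected to turn the ester away from the C7 arm, which is the wrong C2 configuration.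

**The cyclobutane (15 ⇒ 13).** The C2–C1 bond is cut to the monocyclic ester tosylate 13. This is an ionic 1,3-ring closure with inversion at C1. The precursor is a cyclohexene with four contiguous stereocenters. It needs the nucleophile on the α face at C8 and the leaving group on the β face at C1.

**C8–C2 by sigmatropic transfer (13 ⇒ 10 + 11).** The C8–C2 bond is cut to the allylic alcohol 10 and triethyl orthoacetate 11. The rearrangement carries the configuration of the C10–O bond over to C8 and leaves the alkene at C9=C10.

**Sorting three oxygens (10 ⇒ 9 ⇒ 8 ⇒ 7).** The silyl ether on C11, the free C10 hydroxyl and the C1 tosylate come from the acetonide alcohol 7 by tosylation (8), acetonide removal (9) and selective silylation (10). The tosylate is installed early because C1 has no anti hydrogen on either neighbour and cannot eliminate.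

**Methyl for bromine, and the C7 arm (7 ⇒ 6 ⇒ 3 + 4).** The C9 methyl replaces the bromine of 6 by cross-coupling. The C7–C6 bond is cut to the vinyl epoxide 3 and isobutyronitrile 4. The bromine first directs the epoxidation away from its own alkene and is then exchanged.

**Chiral pool (3 ⇒ 2 ⇒ 1).** The epoxide and acetonide lead back to the bromodiol 1. Its two oxygens mark the ring face on which C2 is later attached, so its absolute configuration fixes that of the cage. The auxiliary 24 is one step from diacetone mannose 23.

## Roads not taken

**Alternative 1:** All three rings are cut at once: a sesquiterpene cyclase would convert farnesyl diphosphate A1 into α-longipinene A2, forming C6–C7, C1–C7 and C2–C8 in one enzymatic cascade. No chemical route can match this for the skeleton: one step, all four cage stereocenters, no protecting groups, and supply by fermentation. The weakness lies after the key step. A2 has no oxygen. C11 is allylic and can be oxidised, but C3 and C5 are unactivated methylenes on the nearly mirror-symmetric ring. Two site- and face-selective hydroxylations would be needed, and the two hydroxyls must then be told apart for two different esters; this calls for engineered oxygenases. The chosen plan is far longer, but it places each oxygen by construction (C11 from the diol, C3 and C5 through the N–O bridge) and differentiates the two esters.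

**Alternative 2:** The six-membered ring is cut off a four-membered one: the chiral enamine of the prochiral cyclobutanone A3 would add to crotonoyl chloride A4 and be acylated by the resulting ketene, forming C8–C9 and C1–C11 and giving the dione A5. The route is convergent, sets the absolute configuration with a catalytic amount of chiral amine, already contains the C2 quaternary centre in a symmetric precursor, and delivers the C11 carbonyl with the annulation. If it worked, it would reach a bicyclic core in fewer steps than the chosen plan. The weak points are three. Cyclobutanone enamines are reluctant annulation partners. A5 is a non-enolisable 1,3-dione across a four-membered ring and invites retro-Claisen opening. The C7 carbonyl must still become a C7–H carrying the quaternary C6 on the correct face, which means adding a tertiary carbanion to a strained ketone and deoxygenating a tertiary cyclobutanol. The chosen plan makes the C7–C6 bond early, by a stereospecific epoxide opening on an unstrained ring.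

**Alternative 3:** The cyclobutane bond C7–C8 is cut: anodic oxidation of the N-amino azabicycle A6 would give a 1,1-diazene, which loses N2, and the radical pair would collapse to the nitrile A7. The strained ring is made last from a strain-free precursor, and the C2 quaternary centre is settled before the four-membered ring exists. In this respect it is better than the chosen plan, which relies on a face-selective methylation of a crowded enolate. The weak points are the 1,4-diradical, which can cleave to an open diene or lose configuration at C7 before it recombines, and the absence of precedent for the anodic variant on a bridged ketone. A6 also needs its own multi-step synthesis, and A7 still lacks the seven-membered ring and both oxygens. The chosen plan closes the ring by an ionic displacement with guaranteed inversion at C1 and no fragmentation channel.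

Key step: step 16

Remarks on the chemistry:
- Locants C1–C11 are those of the target skeleton. In the monocyclic intermediates the ring is C1–C11–C10–C9–C8–C7; "α" is the ring face carrying the two oxygens of 1 and "β" the other. In the bicyclic intermediates "syn" and "anti" at C2 and C7 refer to the C9–C11 bridge.
- The mannofuranosyl group in step 16 is defined as the enantiomer that furnishes 26; precedent does not settle the sense of induction for this bridged intramolecular case.

## Route

Step 1
Reactants: 1 (1S,2S)-3-bromocyclohexa-3,5-diene-1,2-diol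
Product: 2 acetonide of 1 (2,2-dimethyl-1,3-dioxolane across the C10 and C11 oxygens)
Conditions: 2,2-dimethoxypropane, TsOH·H2O (cat.), acetone, 0 °C → rt
Reagents that add atoms: 2,2-dimethoxypropane, COC(C)(C)OC
Why: Acid-catalysed transacetalisation of a cis-diol; no stereocenter is touched. The diene acetonide dimerises on standing and is used at once.

Step 2
Reactants: 2 acetonide
Product: 3 β-epoxide at C7–C1 (oxygen on the face opposite the dioxolane), C8=C9–Br kept
Conditions: mCPBA, NaHCO3, CH2Cl2, 0 °C → rt
Reagents that add atoms: mCPBA, O=C(OO)c1cccc(Cl)c1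
Why: Prilezhaev epoxidation. Bromine deactivates the C8=C9 alkene, so the peracid takes C7=C1, and the dioxolane on the α face sends it to the β face, as is established for this diene.

Step 3
Reactants: 3 vinyl epoxide; 4 isobutyronitrile
Product: 6 bromo hydroxy nitrile (C7 α-C(CH3)2CN; C1 β-OH; acetonide; C8=C9–Br), via 2-lithio-2-methylpropanenitrile 5 (not isolated)
Conditions: LiN(i-Pr)2, THF, −78 °C; then 3, −78 → 0 °C; aq. NH4Cl
Reagents that add atoms: none
Why: SN2 opening of a vinyl epoxide by a lithiated nitrile. Attack at the allylic carbon C7, anti to the epoxide oxygen, puts the arm on the α face and leaves the C1 hydroxyl β; C1 is deactivated by the neighbouring dioxolane oxygen.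

Step 4
Reactants: 6 bromo hydroxy nitrile
Product: 7 methyl hydroxy nitrile (CH3 on C9 in place of Br)
Conditions: MeB(OH)2, PdCl2(dppf) (5 mol %), K3PO4, dioxane/H2O, 85 °C
Reagents that add atoms: methylboronic acid, CB(O)O
Why: Suzuki–Miyaura methylation of an alkenyl bromide. The bromine has served as the regiocontrol element in steps 2 and 3; the free alcohol and the nitrile are inert.

Step 5
Reactants: 7 methyl hydroxy nitrile
Product: 8 C1 β-tosylate
Conditions: TsCl, Et3N, Me3N·HCl (cat.), CH2Cl2, 0 °C → rt
Reagents that add atoms: p-toluenesulfonyl chloride, Cc1ccc(cc1)S(Cl)(=O)=O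
Why: Sulfonylation of the only free hydroxyl with retention at C1. Both neighbouring hydrogens (on C11 and C7) are cis to the tosylate, so E2 elimination is not available and the group can be carried through the next four steps.

Step 6
Reactants: 8 tosylate
Product: 9 diol tosylate (C10 α-OH allylic; C11 α-OH)
Conditions: AcOH/H2O (4:1), 45 °C
Reagents that add atoms: none
Why: Hydrolysis of the dioxolane in mild aqueous acid; tosylate, nitrile and the trisubstituted alkene are stable.

Step 7
Reactants: 9 diol tosylate
Product: 10 C11 tert-butyldimethylsilyl ether with free C10 hydroxyl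
Conditions: TBSCl, imidazole, DMF, −20 → 0 °C
Reagents that add atoms: tert-butyldimethylsilyl chloride, CC(C)(C)[Si](C)(C)Cl
Why: Selective silylation of the less hindered of two cis-vicinal hydroxyls. The C10 hydroxyl is pseudo-axial and flanked by the methyl-bearing alkene carbon, while the C11 hydroxyl is equatorial; this is the selectivity known for the hydroxyl remote from the substituted alkene carbon in cyclohexene cis-diols of this origin.

Step 8
Reactants: 10 allylic alcohol; 11 triethyl orthoacetate
Product: 13 ethyl ester (C8 α-CH2CO2Et; alkene C9(CH3)=C10; C11 α-OTBS; C1 β-OTs; C7 α-C(CH3)2CN), via mixed ketene acetal 12 (not isolated)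
Conditions: EtCO2H (cat.), neat 11, 140 °C, EtOH distilled off
Reagents that add atoms: none
Why: Johnson–Claisen rearrangement. The [3,3] shift is suprafacial, so the C8–C2 bond forms on the α face from which the C10–O bond leaves, and the alkene lands at C9=C10, where the target has it.

Step 9
Reactants: 13 ethyl ester tosylate
Product: 15 bicyclo[3.1.1]hept-3-ene ester (new C2–C1 bond; C2 carries H and CO2Et as either epimer; C7 arm anti), via potassium enolate 14 (not isolated)
Conditions: KN(SiMe3)2, THF, −78 → 0 °C
Reagents that add atoms: none
Why: Intramolecular ester-enolate alkylation, a 4-exo-tet 1,3-ring closure of the kind used to make bicyclo[3.1.1]heptanes from 3-sulfonyloxycyclohexyl carbonyl compounds. The enolate carbon on the α face of C8 can reach only the rear of the β C1–O bond, so C1 is inverted and C2 ends cis to the C7 arm; the C2 configuration is immaterial here.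

Step 10
Reactants: 15 bicyclic ester
Product: 17 C2-methylated ester (CH3 syn to the C9–C11 bridge; CO2Et anti), via lithium enolate 16 (not isolated)
Conditions: LiN(i-Pr)2, THF/DMPU, −78 → −20 °C; MeI
Reagents that add atoms: methyl iodide, CI
Why: Enolate alkylation under approach control. The anti face of the planar C2 is covered by the C(CH3)2CN group on C7, so the methyl enters from the face of the C9–C11 bridge whatever the epimer composition of 15.

Step 11
Reactants: 17 methylated ester
Product: 18 primary alcohol (C3–OH)
Conditions: LiBH4, MeOH (1 equiv), THF, 0 → 50 °C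
Reagents that add atoms: none
Why: LiBH4 reduces esters and leaves nitriles untouched; the silyl ether and alkene are inert.

Step 12
Reactants: 18 alcohol
Product: 19 aldehyde (C3)
Conditions: Dess–Martin periodinane, NaHCO3, CH2Cl2, 0 °C → rt
Reagents that add atoms: none
Why: Dess–Martin oxidation of a primary alcohol; the aldehyde has no α-hydrogen and cannot epimerise.

Step 13
Reactants: 19 aldehyde
Product: 20 vinyl nitrile (C2 vinyl anti; C7 C(CH3)2CN anti)
Conditions: Ph3PCH3Br, KN(SiMe3)2, THF, 0 °C → rt
Reagents that add atoms: methyltriphenylphosphonium bromide (as its ylide), C[P+](c1ccccc1)(c1ccccc1)c1ccccc1.[Br-]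
Why: Wittig methylenation of a non-enolisable aldehyde; the nitrile does not react with the ylide.

Step 14
Reactants: 20 vinyl nitrile
Product: 22 vinyl aldehyde (C5 aldehyde), via N-aluminio aldimine 21 (not isolated)
Conditions: i-Bu2AlH, toluene, −78 → 0 °C; aq. tartaric acid
Reagents that add atoms: water, O
Why: i-Bu2AlH adds once to the nitrile and hydrolysis on work-up gives the aldehyde; at or below 0 °C the alkenes are not hydroaluminated.

Step 15
Reactants: 23 2,3:5,6-di-O-isopropylidene-α-mannofuranose
Product: 24 2,3:5,6-di-O-isopropylidenemannose oxime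
Conditions: NH2OH·HCl, NaOAc, EtOH/H2O, rt
Reagents that add atoms: hydroxylamine hydrochloride, NO.Cl
Why: Oxime formation from the latent aldehyde of a furanose hemiacetal; the product is in equilibrium with its N-glycosylhydroxylamine form, which is the reagent of step 16.

Step 16
Reactants: 22 vinyl aldehyde; 24 mannose oxime
Product: 26 bridged isoxazolidine (O on C3, N on C5, N-mannofuranosyl; seven-membered ring closed), via Z-nitrone 25 (not isolated)
Conditions: 24 (1.2 equiv; enantiomer chosen for the C3 configuration of 26), 4 Å molecular sieves, toluene, 110 °C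
Reagents that add atoms: none
Why: Condensation of 22 with the N-glycosylhydroxylamine tautomer of 24 gives the Z-nitrone 25, whose carbon C5 bonds to the alkene terminus C4 while its oxygen bonds to C3 in a concerted thermal [3+2] cycloaddition; the closest known reaction type is the intramolecular nitrone–alkene cycloaddition in its bridged mode, run with an N-glycosyl nitrone as chiral auxiliary. The carbocycle closes as a seven-membered ring through the C4–C5 bond, both alkene carbons becoming ring members, and the isoxazolidine closes as the five-membered ring of the cycloaddition with its N–O unit spanning C3 and C5. The dipole is held at the nitrone level because a nitrile oxide would leave C5=N at this bridgehead, and with C2 and C6 clamped less than 3 Å apart by the cyclobutane that double bond could not be planar. The selectivity that decides the skeleton is regiochemistry: attack of C5 on the unhindered CH2 terminus is the normal orientation for a monosubstituted alkene and gives the ring of the target, whereas attack on C3 would join two neopentyl carbons and build a second bicyclo[3.1.1]heptane on the cyclobutane. Both arms are held cis on the cyclobutane, anti to the C9–C11 bridge, so the reacting ends are already in contact. C3 is the stereocenter that is kept: the cage is nearly mirror-symmetric about the plane through C2, C7 and C10, so the alkene face is selected by the nitrone face that the mannofuranosyl group leaves open, and the auxiliary, not the substrate, is the controlling element. C5 is formed cis to the C3 oxygen, because the two-atom bridge can span only one face, and is erased in step 18.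

Step 17
Reactants: 26 bridged isoxazolidine
Product: 28 amino alcohol (C5–NH2 and C3–OH on the same side of the ring), via N-glycosyl amino alcohol 27 (not isolated)
Conditions: Zn, AcOH (10 equiv), THF/H2O, rt; aq. NaHCO3
Reagents that add atoms: none
Why: Reductive N–O cleavage of an isoxazolidine by zinc in acetic acid. The glycosylamine so formed hydrolyses in the aqueous acid and releases the sugar; C3 is untouched.

Step 18
Reactants: 28 amino alcohol
Product: 31 β-hydroxy ketone (C5 ketone, C3–OH), via N-chloroamine 29 (not isolated), via ketimine 30 (not isolated)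
Conditions: N-chlorosuccinimide, CH2Cl2, 0 °C; DBU, 0 °C → rt; 5% aq. oxalic acid, THF, rt
Reagents that add atoms: water, O
Why: Ruschig deamination of a primary amine on a secondary carbon: N-chlorination, dehydrochlorination to the ketimine, hydrolysis. The C5 centre is erased and C3 is untouched.

Step 19
Reactants: 31 β-hydroxy ketone; 32 isobutyraldehyde
Product: 34 C3 isobutyrate with free C5 hydroxyl (1,3-anti), via isobutyraldehyde hemiacetal 33 (not isolated)
Conditions: 32 (10 equiv), SmI2 (0.3 equiv), THF, −10 °C
Reagents that add atoms: none
Why: Evans–Tishchenko reduction. The C3 hydroxyl and 32 form hemiacetal 33, and within a samarium chelate of the hemiacetal oxygen and the C5 carbonyl the hemiacetal hydrogen shifts to C5 on the face that carries the C3 oxygen. The C5 hydroxyl therefore ends anti to the C3 oxygen, and the isobutyryl group stays on C3.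

Step 20
Reactants: 34 hydroxy isobutyrate
Product: 35 C3 isobutyrate C5 methacrylate, C11 silyl ether
Conditions: methacryloyl chloride, Et3N, DMAP (cat.), CH2Cl2, 0 °C → rt
Reagents that add atoms: methacryloyl chloride, C=C(C)C(Cl)=O
Why: DMAP-catalysed acylation of the only free hydroxyl. Capping C5 directly after step 19 removes any chance of 1,3-acyl migration.

Step 21
Reactants: 35 diester silyl ether
Product: 36 diester allylic alcohol (C11–OH)
Conditions: HF·pyridine, THF/pyridine, 0 °C → rt
Reagents that add atoms: none
Why: Buffered fluoride desilylation; the medium is non-basic, so neither ester migrates and the methacrylate is not attacked.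

Step 22
Reactants: 36 allylic alcohol
Product: 37 CNP0214356.1
Conditions: Dess–Martin periodinane, NaHCO3, CH2Cl2, rt
Reagents that add atoms: none
Why: Dess–Martin oxidation of the secondary allylic alcohol to the C11 enone; the C11 stereocenter disappears and both esters are inert.

## Compound list

1 | (1S,2S)-3-bromocyclohexa-3,5-diene-1,2-diol | O[C@H]1C=CC=C(Br)[C@H]1O | starting material
2 | acetonide of 1 | CC1(C)O[C@H]2C=CC=C(Br)[C@H]2O1 | intermediate
3 | β-epoxide at C7–C1, anti to the dioxolane | CC1(C)O[C@H]2[C@@H]3O[C@@H]3C=C(Br)[C@H]2O1 | intermediate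
4 | isobutyronitrile | CC(C)C#N | starting material
5 | 2-lithio-2-methylpropanenitrile | [Li]C(C)(C)C#N | intermediate (not isolated)
6 | bromo hydroxy nitrile (C7 α arm, C1 β-OH) | CC1(C)O[C@H]2[C@H](O)[C@@H](C(C)(C)C#N)C=C(Br)[C@H]2O1 | intermediate
7 | methyl hydroxy nitrile | CC1(C)O[C@H]2[C@H](O)[C@@H](C(C)(C)C#N)C=C(C)[C@H]2O1 | intermediate
8 | C1 β-tosylate | CC1(C)O[C@H]2[C@H](OS(=O)(=O)c3ccc(C)cc3)[C@@H](C(C)(C)C#N)C=C(C)[C@H]2O1 | intermediate
9 | diol tosylate | O[C@H]1[C@H](OS(=O)(=O)c2ccc(C)cc2)[C@@H](C(C)(C)C#N)C=C(C)[C@H]1O | intermediate
10 | C11 silyl ether, free C10 hydroxyl | CC(C)(C)[Si](C)(C)O[C@H]1[C@H](OS(=O)(=O)c2ccc(C)cc2)[C@@H](C(C)(C)C#N)C=C(C)[C@H]1O | intermediate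
11 | triethyl orthoacetate | CCOC(C)(OCC)OCC | starting material
12 | mixed ketene acetal on the C10 oxygen | CC(C)(C)[Si](C)(C)O[C@H]1[C@H](OS(=O)(=O)c2ccc(C)cc2)[C@@H](C(C)(C)C#N)C=C(C)[C@H]1OC(=C)OCC | intermediate (not isolated)
13 | ethyl ester, C8 α-CH2CO2Et, alkene C9=C10 | CC(C)(C)[Si](C)(C)O[C@H]1[C@H](OS(=O)(=O)c2ccc(C)cc2)[C@@H](C(C)(C)C#N)[C@@H](CC(=O)OCC)C(C)=C1 | intermediate
14 | potassium enolate of 13 | CC(C)(C)[Si](C)(C)O[C@H]1[C@H](OS(=O)(=O)c2ccc(C)cc2)[C@@H](C(C)(C)C#N)[C@@H](C=C([O-])OCC)C(C)=C1.[K+] | intermediate (not isolated)
15 | bicyclo[3.1.1]hept-3-ene ester, C2 epimers (C2 left undefined) | CC(C)(C)[Si](C)(C)O[C@H]1[C@@H]2[C@@H](C(C)(C)C#N)[C@@H](C2C(=O)OCC)C(C)=C1 | intermediate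
16 | lithium enolate of 15 | CC(C)(C)[Si](C)(C)O[C@H]1[C@@H]2[C@@H](C(C)(C)C#N)[C@@H](C2=C([O-])OCC)C(C)=C1.[Li+] | intermediate (not isolated)
17 | C2-methyl ester (CH3 syn, CO2Et anti) | CC(C)(C)[Si](C)(C)O[C@H]1[C@@H]2[C@@H](C(C)(C)C#N)[C@@H]([C@@]2(C)C(=O)OCC)C(C)=C1 | intermediate
18 | primary alcohol (C3–OH) | CC(C)(C)[Si](C)(C)O[C@H]1[C@@H]2[C@@H](C(C)(C)C#N)[C@@H]([C@@]2(C)CO)C(C)=C1 | intermediate
19 | aldehyde (C3) | CC(C)(C)[Si](C)(C)O[C@H]1[C@@H]2[C@@H](C(C)(C)C#N)[C@@H]([C@@]2(C)C=O)C(C)=C1 | intermediate
20 | vinyl nitrile | CC(C)(C)[Si](C)(C)O[C@H]1[C@@H]2[C@@H](C(C)(C)C#N)[C@@H]([C@@]2(C)C=C)C(C)=C1 | intermediate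
21 | N-(diisobutylaluminio) aldimine | CC(C)(C)[Si](C)(C)O[C@H]1[C@@H]2[C@@H](C(C)(C)C=N[Al](CC(C)C)CC(C)C)[C@@H]([C@@]2(C)C=C)C(C)=C1 | intermediate (not isolated)
22 | vinyl aldehyde (C5 aldehyde) | CC(C)(C)[Si](C)(C)O[C@H]1[C@@H]2[C@@H](C(C)(C)C=O)[C@@H]([C@@]2(C)C=C)C(C)=C1 | intermediate
23 | 2,3:5,6-di-O-isopropylidene-α-mannofuranose (one enantiomer; the structures of 23–27 do not show the hand of the sugar) | OC1OC(C2COC(C)(C)O2)C3OC(C)(C)OC13 | starting material
24 | 2,3:5,6-di-O-isopropylidenemannose oxime (C=N geometry immaterial) | ON=CC(O1)C(OC1(C)C)C(O)C(O2)COC2(C)C | intermediate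
25 | N-(α-mannofuranosyl) Z-nitrone of 22 | CC(C)(C)[Si](C)(C)O[C@H]1[C@@H]2[C@@H](C(C)(C)/C=[N+](\[O-])C3OC(C4COC(C)(C)O4)C5OC(C)(C)OC35)[C@@H]([C@@]2(C)C=C)C(C)=C1 | intermediate (not isolated)
26 | bridged isoxazolidine (O on C3, N on C5) | O1N(C5OC(C6COC(C)(C)O6)C7OC(C)(C)OC57)[C@H]2C[C@@H]1[C@@]3(C)[C@@H]4[C@H](O[Si](C)(C)C(C)(C)C)C=C(C)[C@H]3[C@@H]4C2(C)C | intermediate
27 | N-glycosyl amino alcohol | N(C5OC(C6COC(C)(C)O6)C7OC(C)(C)OC57)[C@H]2C[C@@H](O)[C@@]3(C)[C@@H]4[C@H](O[Si](C)(C)C(C)(C)C)C=C(C)[C@H]3[C@@H]4C2(C)C | intermediate (not isolated)
28 | amino alcohol (C5–NH2, C3–OH, syn) | N[C@H]2C[C@@H](O)[C@@]3(C)[C@@H]4[C@H](O[Si](C)(C)C(C)(C)C)C=C(C)[C@H]3[C@@H]4C2(C)C | intermediate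
29 | N-chloroamine | ClN[C@H]2C[C@@H](O)[C@@]3(C)[C@@H]4[C@H](O[Si](C)(C)C(C)(C)C)C=C(C)[C@H]3[C@@H]4C2(C)C | intermediate (not isolated)
30 | ketimine | N=C2C[C@@H](O)[C@@]3(C)[C@@H]4[C@H](O[Si](C)(C)C(C)(C)C)C=C(C)[C@H]3[C@@H]4C2(C)C | intermediate (not isolated)
31 | β-hydroxy ketone (C5=O, C3–OH) | O=C2C[C@@H](O)[C@@]3(C)[C@@H]4[C@H](O[Si](C)(C)C(C)(C)C)C=C(C)[C@H]3[C@@H]4C2(C)C | intermediate
32 | isobutyraldehyde | CC(C)C=O | starting material
33 | hemiacetal of 31 and 32 (hemiacetal carbon undefined) | O=C2C[C@@H](OC(O)C(C)C)[C@@]3(C)[C@@H]4[C@H](O[Si](C)(C)C(C)(C)C)C=C(C)[C@H]3[C@@H]4C2(C)C | intermediate (not isolated)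
34 | C3 isobutyrate, C5 alcohol (anti) | O[C@@H]2C[C@@H](OC(=O)C(C)C)[C@@]3(C)[C@@H]4[C@H](O[Si](C)(C)C(C)(C)C)C=C(C)[C@H]3[C@@H]4C2(C)C | intermediate
35 | C3 isobutyrate, C5 methacrylate, C11 silyl ether | C=C(C)C(=O)O[C@@H]2C[C@@H](OC(=O)C(C)C)[C@@]3(C)[C@@H]4[C@H](O[Si](C)(C)C(C)(C)C)C=C(C)[C@H]3[C@@H]4C2(C)C | intermediate
36 | diester allylic alcohol (C11–OH) | C=C(C)C(=O)O[C@@H]2C[C@@H](OC(=O)C(C)C)[C@@]3(C)[C@@H]4[C@H](O)C=C(C)[C@H]3[C@@H]4C2(C)C | intermediate
37 | CNP0214356.1 | C=C(C)C(=O)O[C@@H]1C[C@@H](OC(=O)C(C)C)[C@@]2(C)[C@@H]3C(=O)C=C(C)[C@H]2[C@@H]3C1(C)C | target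

## Step count and least certain steps

Total: 22 steps. Longest linear sequence: 21 steps (steps 1–14 and 16–22); step 15 prepares the auxiliary.

**Step 16 (key step).** The short, rigid tether also fits bonding of the nitrone carbon to the inner alkene carbon, so regiochemical leakage to the fused adduct is the first concern. The second is weak facial discrimination by the auxiliary, or slow condensation of the neopentyl aldehyde, which would give C3 epimers that have to be separated. The fallback sets out from 18 and returns at 31. Excess MeLi adds to the nitrile and gives, after hydrolysis, the hydroxy methyl ketone F1. Dess–Martin oxidation gives the keto aldehyde F2. Base-mediated aldol condensation (KOH, MeOH) of the methyl ketone onto the non-enolisable aldehyde closes the seven-membered ring as the cycloheptenone F3. Conjugate borylation with B2pin2, CuCl, NaOtBu and a chiral bisphosphine in THF/MeOH gives the β-boryl ketone F4, in which C3 is set by the ligand and not by the cage. Oxidation with NaBO3·4H2O then gives 31.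

**Step 9.** The displacement at C1 may be slow, because C1 is secondary and flanked by the silyloxy-bearing C11 and the neopentyl C7. In that case O-alkylation to a six-membered ketene acetal or decomposition of the enolate could take over. The fallback sets out from 10 and returns at 19. Eschenmoser–Claisen rearrangement with N,N-dimethylacetamide dimethyl acetal gives the dimethylamide F5. Its lithium enolate (LiN(i-Pr)2) is more nucleophilic and alkylates only on carbon, closing the ring to the bicyclic amide F6. Methylation (LiN(i-Pr)2, MeI) gives the C2-methyl amide F7, and Cp2Zr(H)Cl reduces the amide to the aldehyde 19.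

**Step 10.** The α-hydrogen of 15 may lie on the shielded anti face, which would make deprotonation incomplete, and the crowded enolate may react sluggishly with MeI. The fallback sets out from 15 and returns at 19. LiBH4 gives the alcohol F8 and Dess–Martin oxidation the aldehyde F9, whose α-hydrogen is far more acidic. Its potassium enolate (KOtBu, THF) is methylated by MeI from the same open face to give 19.

**Step 7.** Silylation may go to the allylic C10 hydroxyl, or to both, because the neighbouring tosylate crowds C11. The fallback uses that reactivity; it sets out from 9 and returns at 13. Acetylation (Ac2O, pyridine, −20 °C) takes the more reactive hydroxyl to give the C10 acetate F10. TBSOTf/2,6-lutidine protects C11 to give the acetate silyl ether F11. Ireland–Claisen rearrangement (LiN(i-Pr)2, TMSCl, THF, −78 °C → rt) gives the acid F12, and EtI/K2CO3 in DMF gives 13.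

**Step 19.** The hydride shift onto a ketone flanked by a quaternary carbon inside a ring may be slow, leaving room for retro-aldol cleavage under the Lewis-acidic trivalent samarium. The fallback sets out from 31 and returns at 34. Me4NBH(OAc)3 in MeCN/AcOH delivers hydride intramolecularly from a boron ester of the C3 hydroxyl to give the anti-diol F13. Isobutyric anhydride with catalytic DMAP at −20 °C is then expected to acylate the C3 hydroxyl, which is less hindered than the C5 hydroxyl beside the gem-dimethyl carbon, to give 34.

## Further compounds

F1 | step 16 | hydroxy methyl ketone | CC(C)(C)[Si](C)(C)O[C@H]1[C@@H]2[C@@H](C(C)(C)C(C)=O)[C@@H]([C@@]2(C)CO)C(C)=C1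
F2 | step 16 | keto aldehyde | CC(C)(C)[Si](C)(C)O[C@H]1[C@@H]2[C@@H](C(C)(C)C(C)=O)[C@@H]([C@@]2(C)C=O)C(C)=C1
F3 | step 16 | cycloheptenone (C3=C4, C5=O) | O=C2C=C[C@@]3(C)[C@@H]4[C@H](O[Si](C)(C)C(C)(C)C)C=C(C)[C@H]3[C@@H]4C2(C)C
F4 | step 16 | β-boryl ketone | O=C2C[C@@H](B5OC(C)(C)C(C)(C)O5)[C@@]3(C)[C@@H]4[C@H](O[Si](C)(C)C(C)(C)C)C=C(C)[C@H]3[C@@H]4C2(C)C
F5 | step 9 | dimethylamide | CC(C)(C)[Si](C)(C)O[C@H]1[C@H](OS(=O)(=O)c2ccc(C)cc2)[C@@H](C(C)(C)C#N)[C@@H](CC(=O)N(C)C)C(C)=C1
F6 | step 9 | bicyclic amide (C2 undefined) | CC(C)(C)[Si](C)(C)O[C@H]1[C@@H]2[C@@H](C(C)(C)C#N)[C@@H](C2C(=O)N(C)C)C(C)=C1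
F7 | step 9 | C2-methyl amide | CC(C)(C)[Si](C)(C)O[C@H]1[C@@H]2[C@@H](C(C)(C)C#N)[C@@H]([C@@]2(C)C(=O)N(C)C)C(C)=C1
F8 | step 10 | alcohol with C2–H (C2 undefined) | CC(C)(C)[Si](C)(C)O[C@H]1[C@@H]2[C@@H](C(C)(C)C#N)[C@@H](C2CO)C(C)=C1
F9 | step 10 | aldehyde with C2–H (C2 undefined) | CC(C)(C)[Si](C)(C)O[C@H]1[C@@H]2[C@@H](C(C)(C)C#N)[C@@H](C2C=O)C(C)=C1
F10 | step 7 | C10 acetate | O[C@H]1[C@H](OS(=O)(=O)c2ccc(C)cc2)[C@@H](C(C)(C)C#N)C=C(C)[C@H]1OC(C)=O
F11 | step 7 | C10 acetate C11 silyl ether | CC(C)(C)[Si](C)(C)O[C@H]1[C@H](OS(=O)(=O)c2ccc(C)cc2)[C@@H](C(C)(C)C#N)C=C(C)[C@H]1OC(C)=O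
F12 | step 7 | carboxylic acid | CC(C)(C)[Si](C)(C)O[C@H]1[C@H](OS(=O)(=O)c2ccc(C)cc2)[C@@H](C(C)(C)C#N)[C@@H](CC(=O)O)C(C)=C1
F13 | step 19 | anti-diol | O[C@@H]2C[C@@H](O)[C@@]3(C)[C@@H]4[C@H](O[Si](C)(C)C(C)(C)C)C=C(C)[C@H]3[C@@H]4C2(C)C
A1 | alternative 1 | (2E,6E)-farnesyl diphosphate | CC(C)=CCC/C(C)=C/CC/C(C)=C/COP(O)(=O)OP(O)(O)=O
A2 | alternative 1 | α-longipinene | C1CC[C@@]2(C)[C@@H]3CC=C(C)[C@H]2[C@@H]3C1(C)C
A3 | alternative 2 | 3-methyl-3-[(tert-butyldiphenylsilyloxy)methyl]cyclobutanone | CC1(CO[Si](c2ccccc2)(c2ccccc2)C(C)(C)C)CC(=O)C1
A4 | alternative 2 | (E)-crotonoyl chloride | C/C=C/C(Cl)=O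
A5 | alternative 2 | bicyclo[3.1.1]heptane-2,6-dione | CC(C)(C)[Si](c1ccccc1)(c1ccccc1)OC[C@@]2(C)[C@@H]3C(=O)C[C@@H](C)[C@H]2C3=O
A6 | alternative 3 | N-amino 6-azabicyclo[3.2.1]octanone | N#C[C@@]2(C)[C@@H]3C(=O)CC[C@H]2N(N)[C@@H]3C(C)(C)C=C
A7 | alternative 3 | bicyclo[3.1.1]heptanone nitrile | N#C[C@@]2(C)[C@@H]3C(=O)CC[C@H]2[C@@H]3C(C)(C)C=C
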